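**Retrosynthetic overview**

1. Ring numbering used throughout: C1 = quaternary carbon (methyl, 4-methylpent-3-enyl), C2=C3, C4 (senecioyloxy), C5 (methyl, OH), C6=C7, C8 (ketone), C9 (CH2OH), C10, C11.
2. Key disconnection C4–C5: the 11-membered carbocycle, the only ring, is closed by a titanium-induced intramolecular pinacol coupling of an acyclic enal (C4) and methyl enone (C5). The enabling feature is that the C4/C5 vicinal diol lies between the C2=C3 and C6=C7 E-olefins (a 1,5-diene-3,4-diol), so both carbinol carbons arise from conjugated carbonyl groups.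
3. The precursor carries C8 one oxidation level lower, as an R-configured OTES carbinol. This keeps a dienone away from the reductant and serves as a temporary stereocentre that steers the coupling. C9–CH2OH is carried as a TBDPS ether.
4. Acyclic chain: C8–C9 by Ni/Cr coupling of a (Z)-alkenyl iodide with (E)-4-oxopent-2-enal; C9=C10 by iodo-Wittig olefination; C1 by copper-catalysed enantioselective allylic substitution of geranyl diethyl phosphate with an alkenylboronate.
5. After ring closure: acylation of O4, deprotection and oxidation at C8, final desilylation.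

Key step: step 12

Remark: in steps 2 and 9 the antipode of the chiral ligand is the one that delivers the configuration drawn (S at C1, R at C8); both antipodes of each ligand are accessible.

**Route**

Step 1
Reactants: 1 geraniol
Product: 2 geranyl diethyl phosphate
Conditions: ClP(O)(OEt)2, pyridine, DMAP (cat.), CH2Cl2, 0 → 23 °C
Reagents that add atoms: diethyl chlorophosphate, CCOP(=O)(Cl)OCC
Why: O-Phosphorylation of the primary allylic alcohol (pyridine as HCl acceptor) installs the leaving group for the copper-catalysed SN2′ step without touching the E-olefin; no stereocentre is formed.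

Step 2
Reactants: 2 geranyl diethyl phosphate; 3 (E)-3,3-diethoxyprop-1-enylboronic acid pinacol ester
Product: 4 (2E,4S)-4-ethenyl-1,1-diethoxy-4,8-dimethylnona-2,7-diene
Conditions: CuCl (5 mol%), chiral sulfonate-bearing imidazolinium salt (NHC precursor, 5.5 mol%), NaOMe (1.5 equiv), THF, 60 °C
Reagents that add atoms: none
Why: Copper/NHC-catalysed enantioselective allylic substitution (SN2′): methoxide activates the alkenyl–B(pin) bond, the alkenylcopper adds to the γ-carbon of the E-trisubstituted allylic phosphate with retention of the alkenyl geometry, and the chiral NHC selects the olefin face, so that the fixed E geometry of 2 translates methyl versus homoprenyl into the S quaternary centre C1.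

Step 3
Reactants: 4 (2E,4S)-4-ethenyl-1,1-diethoxy-4,8-dimethylnona-2,7-diene
Product: 6 (3S,4E)-6,6-diethoxy-3-methyl-3-(4-methylpent-3-enyl)hex-4-en-1-ol, via B-alkyl-9-BBN adduct 5 (not isolated)
Conditions: 9-BBN, THF, 0 → 23 °C; then NaOH, H2O2, 0 °C
Reagents that add atoms: hydrogen peroxide, OO (hydroxyl oxygen of 6); 9-borabicyclo[3.3.1]nonane, B1C2CCCC1CCC2 (boron of intermediate 5 only)
Why: Hydroboration–oxidation with 9-BBN, whose steric demand places boron on the terminal carbon of the monosubstituted vinyl group and leaves the 1,2-disubstituted and trisubstituted olefins alone; C1 is untouched (it is labelled R in 5 only because boron lowers the CIP rank of that branch).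

Step 4
Reactants: 6 (3S,4E)-6,6-diethoxy-3-methyl-3-(4-methylpent-3-enyl)hex-4-en-1-ol
Product: 7 (3S,4E)-6,6-diethoxy-3-methyl-3-(4-methylpent-3-enyl)hex-4-enal
Conditions: Dess–Martin periodinane, pyridine, CH2Cl2, 0 → 23 °C
Reagents that add atoms: none
Why: Dess–Martin oxidation of the primary alcohol to the aldehyde under pyridine buffering, which keeps the acid-labile allylic acetal intact and cannot affect the quaternary centre.

Step 5
Reactants: 7 (3S,4E)-6,6-diethoxy-3-methyl-3-(4-methylpent-3-enyl)hex-4-enal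
Product: 8 ethyl (2Z,5S,6E)-8,8-diethoxy-2-iodo-5-methyl-5-(4-methylpent-3-enyl)octa-2,6-dienoate
Conditions: Ph3P=CHCO2Et, NIS, CH2Cl2, −20 °C; then 7, K2CO3, 23 °C
Reagents that add atoms: ethyl (triphenylphosphoranylidene)acetate, CCOC(=O)C=P(c1ccccc1)(c1ccccc1)c1ccccc1; N-iodosuccinimide, O=C1CCC(=O)N1I
Why: Halo-Wittig olefination: iodination of the stabilised ylide in the flask gives the α-iodo ylide, whose reaction with the aldehyde places the ester trans to the chain, i.e. gives the (Z)-α-iodo enoate with iodine cis to C11 (the future C9=C10 geometry).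

Step 6
Reactants: 8 ethyl (2Z,5S,6E)-8,8-diethoxy-2-iodo-5-methyl-5-(4-methylpent-3-enyl)octa-2,6-dienoate
Product: 9 (2Z,5S,6E)-8,8-diethoxy-2-iodo-5-methyl-5-(4-methylpent-3-enyl)octa-2,6-dien-1-ol
Conditions: DIBAL-H (2.5 equiv), CH2Cl2, −78 °C
Reagents that add atoms: none
Why: DIBAL-H 1,2-reduction of the ester to the allylic alcohol at low temperature, under which the alkenyl iodide, the acetal and the olefin geometries are stable.

Step 7
Reactants: 9 (2Z,5S,6E)-8,8-diethoxy-2-iodo-5-methyl-5-(4-methylpent-3-enyl)octa-2,6-dien-1-ol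
Product: 10 TBDPS ether of 9
Conditions: TBDPSCl, imidazole, DMF, 23 °C
Reagents that add atoms: tert-butyl(chloro)diphenylsilane, CC(C)(C)[Si](Cl)(c1ccccc1)c1ccccc1
Why: Silylation of the primary alcohol gives the robust TBDPS ether, which should survive every later step up to the last one.

Step 8
Reactants: 11 2-methylfuran
Product: 13 (2E)-4-oxopent-2-enal, via (2Z)-4-oxopent-2-enal 12 (not isolated)
Conditions: NBS, NaHCO3, acetone/H2O (10:1), −15 °C; then pyridine, 23 °C
Reagents that add atoms: water, O
Why: Oxidative ring opening of the furan (bromonium addition, attack of water, opening of the 2-hydroxy-2,5-dihydrofuran) gives the Z keto-enal, which pyridine isomerises to the E isomer by reversible conjugate addition.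

Step 9
Reactants: 10 TBDPS ether of 9; 13 (2E)-4-oxopent-2-enal
Product: 14 (3E,5R,6Z,9S,10E)-6-(TBDPS-oxymethyl)-12,12-diethoxy-5-hydroxy-9-methyl-9-(4-methylpent-3-enyl)dodeca-3,6,10-trien-2-one
Conditions: CrCl2 (4 equiv), NiCl2 (2 mol%), chiral 2-(2-methanesulfonamidophenyl)oxazoline ligand (4.4 equiv), Et3N (4.4 equiv), THF, 23 °C
Reagents that add atoms: none
Why: Nozaki–Hiyama–Kishi coupling: nickel-catalysed formation of the alkenyl species of trivalent chromium with retention of the Z geometry and aldehyde-selective 1,2-addition (the methyl ketone of 13 is spared), the chromium-bound chiral sulfonamide ligand selecting the aldehyde face and so setting the temporary C8 stereocentre as R.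

Step 10
Reactants: 14 (3E,5R,6Z,9S,10E)-6-(TBDPS-oxymethyl)-12,12-diethoxy-5-hydroxy-9-methyl-9-(4-methylpent-3-enyl)dodeca-3,6,10-trien-2-one
Product: 15 (2E,4S,6Z,8R,9E)-7-(TBDPS-oxymethyl)-8-hydroxy-4-methyl-4-(4-methylpent-3-enyl)-11-oxododeca-2,6,9-trienal
Conditions: PPTS (cat.), acetone/H2O (10:1), 23 °C
Reagents that add atoms: water, O
Why: Acid-catalysed acetal hydrolysis, very fast for an α,β-unsaturated acetal (allyl-stabilised oxocarbenium ion) and carried out before O8 is silylated so that no acid-labile TES ether is exposed.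

Step 11
Reactants: 15 (2E,4S,6Z,8R,9E)-7-(TBDPS-oxymethyl)-8-hydroxy-4-methyl-4-(4-methylpent-3-enyl)-11-oxododeca-2,6,9-trienal
Product: 16 TES ether of 15 (keto-enal)
Conditions: TESCl, imidazole, DMF, 0 °C
Reagents that add atoms: chlorotriethylsilane, CC[Si](Cl)(CC)CC
Why: Silylation of the secondary alcohol as its TES ether, which masks O8 during the reductive step and can later be removed without loss of the TBDPS group.

Step 12
Reactants: 16 TES ether of 15 (keto-enal)
Product: 17 macrocyclic diol (1S,4R,5R,8R; 2E,6E,9Z)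
Conditions: TiCl3(DME)1.5 (10 equiv), Zn–Cu couple (25 equiv), DME, reflux, then 25 °C; 16 added over 30 h by syringe pump (final ≤ 2 mM); aq. K2CO3 work-up
Reagents that add atoms: none
Why: Low-valent titanium reduces the two conjugated carbonyl groups to titanium-bound ketyls, which couple between C4 and C5 to a titanium pinacolate that is hydrolysed to the diol on work-up, and at 25 °C the pinacolate is not deoxygenated to the olefin (McMurry-type pinacol coupling). The closest known reaction type is the titanium-induced intramolecular pinacol coupling of keto-aldehydes and of conjugated dialdehydes to 10- to 14-membered cyclic 1,2-diols. The 11-membered carbocycle closes head-to-tail between the two chain termini (both carbinol carbons become ring atoms) under syringe-pump dilution. The relative configuration of C4 and C5 (4R*,5R*, oxygens trans on the ring) should follow from the anti arrangement of the two O–Ti bonds that this coupling prefers in medium and large rings, and the absolute sense is steered by the temporary 8R centre: with C8–H eclipsing C6=C7 the OTES group points away from the forming ring, the C9 arm and hence C4 reach C5 on the enone face syn to the C8–C9 bond, and with the titanium-bound oxygen s-trans to C6=C7 this face gives 5R. The step needs coupling at the carbonyl carbons and not at the β-carbons, which the titanium–oxygen template and the hindered β-positions (C2 next to quaternary C1, C7 next to the silyloxy-bearing C8) should secure, and it needs cyclisation to outrun oligomerisation, which slow addition secures. The remote C1 centre (methyl versus CH2R) is expected to contribute little, which is why the control element is placed at C8.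

Step 13
Reactants: 17 macrocyclic diol; 18 3-methylbut-2-enoyl chloride
Product: 19 C4 senecioate of 17
Conditions: pyridine, DMAP (cat.), CH2Cl2, 0 °C
Reagents that add atoms: none
Why: Acylation with the acid chloride (DMAP catalysis) is selective for the secondary allylic C4–OH over the hindered tertiary C5–OH, and pyridine as the only base avoids vinylketene formation and thus deconjugation of the senecioyl group.

Step 14
Reactants: 19 C4 senecioate of 17
Product: 20 C8 alcohol (TES removed)
Conditions: HF·pyridine, pyridine, THF, 0 °C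
Reagents that add atoms: none
Why: Fluoride-mediated desilylation in which buffered HF·pyridine at 0 °C cleaves the secondary TES ether while the primary TBDPS ether, the ester and the tertiary allylic alcohol remain.

Step 15
Reactants: 20 C8 alcohol
Product: 21 TBDPS ether of the target (C8 ketone)
Conditions: Dess–Martin periodinane, pyridine, CH2Cl2, 0 → 23 °C
Reagents that add atoms: none
Why: Dess–Martin oxidation of the doubly allylic secondary alcohol gives the cross-conjugated dienone (the tertiary C5–OH cannot be oxidised), and the temporary C8 stereocentre is erased.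

Step 16
Reactants: 21 TBDPS ether of the target
Product: 22 target, CID15817377
Conditions: HF·pyridine, THF, 23 °C
Reagents that add atoms: none
Why: Fluoride-mediated cleavage of the TBDPS ether under non-basic conditions, which avoids acyl migration from O4 to O5 and base-induced damage to the γ-hydroxy dienone.

**Compound list**

1 | geraniol, (2E)-3,7-dimethylocta-2,6-dien-1-ol | CC(C)=CCC/C(C)=C/CO | starting material
2 | geranyl diethyl phosphate | CC(C)=CCC/C(C)=C/COP(=O)(OCC)OCC | intermediate
3 | (E)-2-(3,3-diethoxyprop-1-en-1-yl)-4,4,5,5-tetramethyl-1,3,2-dioxaborolane | CCOC(OCC)/C=C/B1OC(C)(C)C(C)(C)O1 | starting material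
4 | (2E,4S)-4-ethenyl-1,1-diethoxy-4,8-dimethylnona-2,7-diene | C=C[C@](C)(CCC=C(C)C)/C=C/C(OCC)OCC | intermediate
5 | 9-[(3R,4E)-6,6-diethoxy-3-methyl-3-(4-methylpent-3-en-1-yl)hex-4-en-1-yl]-9-borabicyclo[3.3.1]nonane | C1CCC2CCCC1B2CC[C@](C)(CCC=C(C)C)/C=C/C(OCC)OCC | intermediate (not isolated)
6 | (3S,4E)-6,6-diethoxy-3-methyl-3-(4-methylpent-3-en-1-yl)hex-4-en-1-ol | OCC[C@](C)(CCC=C(C)C)/C=C/C(OCC)OCC | intermediate
7 | (3S,4E)-6,6-diethoxy-3-methyl-3-(4-methylpent-3-en-1-yl)hex-4-enal | O=CC[C@](C)(CCC=C(C)C)/C=C/C(OCC)OCC | intermediate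
8 | ethyl (2Z,5S,6E)-8,8-diethoxy-2-iodo-5-methyl-5-(4-methylpent-3-en-1-yl)octa-2,6-dienoate | CCOC(=O)/C(I)=C/C[C@](C)(CCC=C(C)C)/C=C/C(OCC)OCC | intermediate
9 | (2Z,5S,6E)-8,8-diethoxy-2-iodo-5-methyl-5-(4-methylpent-3-en-1-yl)octa-2,6-dien-1-ol | OC/C(I)=C/C[C@](C)(CCC=C(C)C)/C=C/C(OCC)OCC | intermediate
10 | tert-butyl{[(2Z,5S,6E)-8,8-diethoxy-2-iodo-5-methyl-5-(4-methylpent-3-en-1-yl)octa-2,6-dien-1-yl]oxy}diphenylsilane | CC(C)(C)[Si](OC/C(I)=C/C[C@](C)(CCC=C(C)C)/C=C/C(OCC)OCC)(c1ccccc1)c1ccccc1 | intermediate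
11 | 2-methylfuran | Cc1ccco1 | starting material
12 | (2Z)-4-oxopent-2-enal | CC(=O)/C=C\C=O | intermediate (not isolated)
13 | (2E)-4-oxopent-2-enal | CC(=O)/C=C/C=O | intermediate
14 | (3E,5R,6Z,9S,10E)-6-{[(tert-butyldiphenylsilyl)oxy]methyl}-12,12-diethoxy-5-hydroxy-9-methyl-9-(4-methylpent-3-en-1-yl)dodeca-3,6,10-trien-2-one | CC(=O)/C=C/[C@@H](O)/C(CO[Si](c1ccccc1)(c1ccccc1)C(C)(C)C)=C\C[C@](C)(CCC=C(C)C)/C=C/C(OCC)OCC | intermediate
15 | (2E,4S,6Z,8R,9E)-7-{[(tert-butyldiphenylsilyl)oxy]methyl}-8-hydroxy-4-methyl-4-(4-methylpent-3-en-1-yl)-11-oxododeca-2,6,9-trienal | CC(=O)/C=C/[C@@H](O)/C(CO[Si](c1ccccc1)(c1ccccc1)C(C)(C)C)=C\C[C@](C)(CCC=C(C)C)/C=C/C=O | intermediate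
16 | (2E,4S,6Z,8R,9E)-7-{[(tert-butyldiphenylsilyl)oxy]methyl}-4-methyl-4-(4-methylpent-3-en-1-yl)-11-oxo-8-[(triethylsilyl)oxy]dodeca-2,6,9-trienal | CC(=O)/C=C/[C@@H](O[Si](CC)(CC)CC)/C(CO[Si](c1ccccc1)(c1ccccc1)C(C)(C)C)=C\C[C@](C)(CCC=C(C)C)/C=C/C=O | intermediate
17 | (1S,4R,5R,8R)-9-{[(tert-butyldiphenylsilyl)oxy]methyl}-1,5-dimethyl-1-(4-methylpent-3-en-1-yl)-8-[(triethylsilyl)oxy]cycloundeca-2E,6E,9Z-triene-4,5-diol (overview numbering) | CC(C)=CCC[C@]1(C)/C=C/[C@@H](O)[C@](C)(O)/C=C/[C@@H](O[Si](CC)(CC)CC)/C(CO[Si](c2ccccc2)(c2ccccc2)C(C)(C)C)=C\C1 | intermediate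
18 | 3-methylbut-2-enoyl chloride | CC(C)=CC(=O)Cl | starting material
19 | (1S,4R,5R,8R)-4-O-(3-methylbut-2-enoyl) ester of 17 | CC(C)=CCC[C@]1(C)/C=C/[C@@H](OC(=O)C=C(C)C)[C@](C)(O)/C=C/[C@@H](O[Si](CC)(CC)CC)/C(CO[Si](c2ccccc2)(c2ccccc2)C(C)(C)C)=C\C1 | intermediate
20 | (1S,4R,5R,8R)-9-{[(tert-butyldiphenylsilyl)oxy]methyl}-5,8-dihydroxy-1,5-dimethyl-1-(4-methylpent-3-en-1-yl)cycloundeca-2E,6E,9Z-trien-4-yl 3-methylbut-2-enoate | CC(C)=CCC[C@]1(C)/C=C/[C@@H](OC(=O)C=C(C)C)[C@](C)(O)/C=C/[C@@H](O)/C(CO[Si](c2ccccc2)(c2ccccc2)C(C)(C)C)=C\C1 | intermediate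
21 | (1S,4R,5R)-9-{[(tert-butyldiphenylsilyl)oxy]methyl}-5-hydroxy-1,5-dimethyl-1-(4-methylpent-3-en-1-yl)-8-oxocycloundeca-2E,6E,9Z-trien-4-yl 3-methylbut-2-enoate | CC(C)=CCC[C@]1(C)/C=C/[C@@H](OC(=O)C=C(C)C)[C@](C)(O)/C=C/C(=O)/C(CO[Si](c2ccccc2)(c2ccccc2)C(C)(C)C)=C\C1 | intermediate
22 | CID15817377, (1S,4R,5R)-5-hydroxy-9-(hydroxymethyl)-1,5-dimethyl-1-(4-methylpent-3-en-1-yl)-8-oxocycloundeca-2E,6E,9Z-trien-4-yl 3-methylbut-2-enoate | CC(C)=CCC[C@]1(C)/C=C/[C@@H](OC(=O)C=C(C)C)[C@](C)(O)/C=C/C(=O)/C(CO)=C\C1 | target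

**Step count and risks**

Total step count: 16 (steps 1–7 and 9–16 in the main line, step 8 for the C5–C8 partner).
Longest linear sequence: 15 steps (1 → 22).

Steps most likely to fail:

1. Step 12. The threo preference of the ketyl–ketyl coupling may erode, so that the two oxygens end cis on the ring (C4 epimer); over-reduction of the γ-silyloxy enone is a second concern. Fallback: the route sets out from 16 as before, and the 4-epimeric diol, (1S,4S,5R,8R)-configured macrocyclic diol F1, is not discarded. Mitsunobu esterification of F1 with 3-methylbut-2-enoic acid (PPh3, diisopropyl azodicarboxylate, toluene, 0 °C) inverts C4 while it installs the ester and should give 19 directly, where the route is rejoined. The stereochemistry at C4 is then set by substitution, not by the coupling.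

2. Step 9. Divalent chromium may reduce the doubly activated olefin of 13 in competition with the coupling, and ligand control at C8 may be incomplete with this small, reactive aldehyde. Fallback: the route sets out from 10, which is coupled under the same Ni/Cr conditions with acrolein to give the divinyl carbinol (3R,4Z,7S,8E)-4-{[(tert-butyldiphenylsilyl)oxy]methyl}-10,10-diethoxy-7-methyl-7-(4-methylpent-3-en-1-yl)deca-1,4,8-trien-3-ol F2. Cross-metathesis of its terminal vinyl group with but-3-en-2-one (second-generation Hoveyda–Grubbs catalyst, CH2Cl2, 40 °C) then builds the E-enone and returns to 14.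

3. Step 2. Enantioface discrimination between methyl and homoprenyl at the γ-carbon may be insufficient, and SN2 substitution may leak in. Fallback: the route sets out from 1 and sets C1 by stereospecific epoxide opening instead of catalysis. Sharpless asymmetric epoxidation (D-(−)-diethyl tartrate, Ti(OiPr)4, t-BuOOH) gives (2R,3R)-2,3-epoxygeraniol F3. The diethylalkynylalane made from 3,3-diethoxyprop-1-yne (n-BuLi, Et2AlCl, toluene) opens the epoxide at the tertiary carbon with inversion to (2S,3R)-3-(3,3-diethoxyprop-1-yn-1-yl)-3,7-dimethyloct-6-ene-1,2-diol F4. NaIO4 cleaves the diol to (2R)-5,5-diethoxy-2-methyl-2-(4-methylpent-3-en-1-yl)pent-3-ynal F5, and Wittig methylenation (Ph3P=CH2) gives (3S)-6,6-diethoxy-3-methyl-3-(4-methylpent-3-en-1-yl)hex-1-en-4-yne F6. Ruthenium-catalysed trans-hydrosilylation ([Cp*Ru(MeCN)3]PF6, (EtO)3SiH) to the vinylsilane triethoxy[(2Z,4S)-4-ethenyl-1,1-diethoxy-4,8-dimethylnona-2,7-dien-2-yl]silane F7, followed by protodesilylation (CuI, TBAF), delivers the E-olefin and returns to 4.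

Further compounds

F1 | step 12 | (1S,4S,5R,8R)-9-{[(tert-butyldiphenylsilyl)oxy]methyl}-1,5-dimethyl-1-(4-methylpent-3-en-1-yl)-8-[(triethylsilyl)oxy]cycloundeca-2E,6E,9Z-triene-4,5-diol (C4 epimer of 17) | CC(C)=CCC[C@]1(C)/C=C/[C@H](O)[C@](C)(O)/C=C/[C@@H](O[Si](CC)(CC)CC)/C(CO[Si](c2ccccc2)(c2ccccc2)C(C)(C)C)=C\C1
F2 | step 9 | (3R,4Z,7S,8E)-4-{[(tert-butyldiphenylsilyl)oxy]methyl}-10,10-diethoxy-7-methyl-7-(4-methylpent-3-en-1-yl)deca-1,4,8-trien-3-ol | C=C[C@@H](O)/C(CO[Si](c1ccccc1)(c1ccccc1)C(C)(C)C)=C\C[C@](C)(CCC=C(C)C)/C=C/C(OCC)OCC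
F3 | step 2 | [(2R,3R)-3-methyl-3-(4-methylpent-3-en-1-yl)oxiran-2-yl]methanol | OC[C@H]1O[C@]1(C)CCC=C(C)C
F4 | step 2 | (2S,3R)-3-(3,3-diethoxyprop-1-yn-1-yl)-3,7-dimethyloct-6-ene-1,2-diol | OC[C@@H](O)[C@](C)(CCC=C(C)C)C#CC(OCC)OCC
F5 | step 2 | (2R)-5,5-diethoxy-2-methyl-2-(4-methylpent-3-en-1-yl)pent-3-ynal | O=C[C@](C)(CCC=C(C)C)C#CC(OCC)OCC
F6 | step 2 | (3S)-6,6-diethoxy-3-methyl-3-(4-methylpent-3-en-1-yl)hex-1-en-4-yne | C=C[C@](C)(CCC=C(C)C)C#CC(OCC)OCC
F7 | step 2 | triethoxy[(2Z,4S)-4-ethenyl-1,1-diethoxy-4,8-dimethylnona-2,7-dien-2-yl]silane | C=C[C@](C)(CCC=C(C)C)/C=C(\[Si](OCC)(OCC)OCC)C(OCC)OCC
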